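The indole is cut at N1–C7a of the pyrrole ring, which leads back to an α-azidocinnamate carrying a 2,5-dibromophenyl group. Heating this vinyl azide drives off N2 and ties the nitrogen to an ortho carbon of the benzene ring. The five-membered ring and the whole 4,7-dibromoindole core therefore appear in one operation without added reagent. The step exploits the bromines at C4 and C7 of the benzo ring. Of the two ring carbons flanking C3a, C4 is occupied by Br and only C7a carries H, so one regioisomer alone can form. Afterwards C3 is brominated first, and the C2 ester, once hydrolysed, is exchanged for chlorine by decarboxylative chlorination.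

Key step: step 2

Remark on stereochemistry: the target is planar and has no stereocentre, so it is achiral and no enantiomer has to be selected. The only stereo-element of the route is the Z alkene of 4, which is erased in step 2.

Remark on sequence: C3 is brominated before the carboxyl group is exchanged. Cu(II) chloride and N–F oxidants halogenate a free indole C3, and with C3 closed the last step can act only at C2.

Step 1
Reactants: 1 2,5-dibromobenzaldehyde; 2 ethyl azidoacetate
Product: 4 ethyl (Z)-2-azido-3-(2,5-dibromophenyl)acrylate, via aldol adduct 3 (not isolated)
Conditions: NaOEt (3–4 equiv), 2 (3–4 equiv), EtOH, −15 °C to 0 °C; aq. NH4Cl; concentration below 40 °C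
Reagents that add atoms: none
Why: Knoevenagel-type aldol/E1cB condensation (first half of the Hemetsberger–Knittel sequence), in which the azidoacetate enolate adds to the non-enolisable aldehyde and aldolate 3 expels hydroxide with the aryl group ending trans to the ester (Z alkene) on steric grounds, while cold, matched ethoxide limits azide breakdown and ester exchange.

Step 2
Reactants: 4 ethyl (Z)-2-azido-3-(2,5-dibromophenyl)acrylate
Product: 6 ethyl 4,7-dibromo-1H-indole-2-carboxylate, via 2H-azirine ester 5 (not isolated)
Conditions: xylenes, reflux (ca. 140 °C), slow addition of a dilute solution of 4, N2 atmosphere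
Reagents that add atoms: none
Why: This is the Hemetsberger–Knittel indole synthesis: near 140 °C vinyl azide 4 loses N2 to give 2H-azirine 5, which equilibrates thermally with its ring-opened vinyl nitrene form. The five-atom array N–C2–C3–C3a–C7a, holding six electrons, closes by a 1,5-electrocyclisation that makes the N1–C7a bond and the pyrrole ring, and a 1,5-hydrogen shift from C7a to N1 then restores both aromatic rings. No stereocentre is created, and the Z geometry of 4 and the transient stereocentre of 5 both vanish in planar 6. The only selectivity needed is between the two ortho carbons of the aryl ring, and the substrate settles it because the carbon that becomes C4 bears Br and has no hydrogen to shift, whereas the carbon that becomes C7a is a C–H. No metal, base or reductant is present, so both C–Br bonds and the ester should pass through untouched. Slow addition to hot solvent keeps the azide inventory and the azirine concentration low, which favours ring closure over bimolecular decay.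

Step 3
Reactants: 6 ethyl 4,7-dibromo-1H-indole-2-carboxylate
Product: 7 ethyl 3,4,7-tribromo-1H-indole-2-carboxylate
Conditions: NBS (1.05 equiv), DMF, 0 °C to rt, dark
Reagents that add atoms: N-bromosuccinimide, O=C1CCC(=O)N1Br
Why: Electrophilic aromatic substitution at C3, a routine reaction of indole-2-carboxylates, should be site-selective because C3 is the only enamine-type C–H left and the benzo ring is deactivated by two bromines.

Step 4
Reactants: 7 ethyl 3,4,7-tribromo-1H-indole-2-carboxylate
Product: 8 3,4,7-tribromo-1H-indole-2-carboxylic acid
Conditions: LiOH·H2O, THF/EtOH/H2O, 40 °C; then 1 M HCl, 0 °C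
Reagents that add atoms: lithium hydroxide, [Li+].[OH-]
Why: Ester saponification (BAc2), in which hydroxide first removes the N–H proton so that the electron-rich indolide resists addition–elimination at C3–Br, only the ester carbonyl is attacked, and cold acidification frees the acid without loss of CO2.

Step 5
Reactants: 8 3,4,7-tribromo-1H-indole-2-carboxylic acid
Product: 9 3,4,7-tribromo-2-chloro-1H-indole
Conditions: [Cu(MeCN)4]BF4 (cat.), ZnCl2, 1-fluoro-2,4,6-trimethylpyridinium BF4, MeCN, 365 nm LED, rt
Reagents that add atoms: zinc chloride, [Cl-].[Zn+2].[Cl-]
Why: Copper ligand-to-metal charge-transfer halodecarboxylation of a heteroaryl carboxylic acid, in which the photoexcited Cu(II) carboxylate of 8 undergoes Cu–O homolysis, the aroyloxy radical loses CO2, the C2 σ-radical is captured by Cu(II) chloride and released as C2–Cl by reductive elimination from Cu(III), and the N–F salt re-oxidises Cu(I), while C3 is already substituted and copper does not engage aryl C–Br bonds at room temperature.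

Compound list
1 | 2,5-dibromobenzaldehyde | O=Cc1cc(Br)ccc1Br | starting material
2 | ethyl azidoacetate | CCOC(=O)CN=[N+]=[N-] | starting material
3 | ethyl 2-azido-3-(2,5-dibromophenyl)-3-hydroxypropanoate (aldol adduct, racemic diastereomer mixture, present as its sodium alkoxide, not isolated) | CCOC(=O)C(N=[N+]=[N-])C(O)c1cc(Br)ccc1Br | intermediate
4 | ethyl (Z)-2-azido-3-(2,5-dibromophenyl)acrylate (aryl trans to the ester, cis to the azide) | CCOC(=O)/C(N=[N+]=[N-])=C/c1cc(Br)ccc1Br | intermediate
5 | ethyl 2-(2,5-dibromophenyl)-2H-azirine-3-carboxylate (racemic, not isolated) | CCOC(=O)C1=NC1c1cc(Br)ccc1Br | intermediate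
6 | ethyl 4,7-dibromo-1H-indole-2-carboxylate | CCOC(=O)c1cc2c(Br)ccc(Br)c2[nH]1 | intermediate
7 | ethyl 3,4,7-tribromo-1H-indole-2-carboxylate | CCOC(=O)c1[nH]c2c(Br)ccc(Br)c2c1Br | intermediate
8 | 3,4,7-tribromo-1H-indole-2-carboxylic acid | OC(=O)c1[nH]c2c(Br)ccc(Br)c2c1Br | intermediate
9 | 3,4,7-tribromo-2-chloro-1H-indole (achiral) | Clc1[nH]c2c(Br)ccc(Br)c2c1Br | target
10 | (2,5-dibromophenyl)hydrazine (needed only for the fallback to step 2) | NNc1cc(Br)ccc1Br | starting material
11 | ethyl pyruvate (needed only for the fallback to step 2) | CCOC(=O)C(C)=O | starting material

Total step count: 5. Longest linear sequence: 5 (1 → 4 → 6 → 7 → 8 → 9).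

Steps most likely to fail

1. Step 5.
- **What may go wrong:** CO2 loss from the heteroaroyloxy radical may be sluggish. The C2 radical may abstract hydrogen from acetonitrile. The N–F salt may oxidise the free N–H indole. Light may cause loss of bromine.
- **Fallback:** a polar route instead of a radical one, in which the carboxyl group is simply discarded. It sets out from 6 and comes back at 9. Ester 6 is saponified to 4,7-dibromo-1H-indole-2-carboxylic acid F1. This is protodecarboxylated (cat. Ag2CO3, AcOH, DMSO, 120 °C) to 4,7-dibromo-1H-indole F2. Boc2O/DMAP gives tert-butyl 4,7-dibromoindole-1-carboxylate F3. LDA at −78 °C removes the C2 proton; an amide base rather than an alkyllithium is chosen so that Br/Li exchange is avoided. Hexachloroethane then delivers tert-butyl 4,7-dibromo-2-chloroindole-1-carboxylate F4. K2CO3 in MeOH removes the carbamate to give 4,7-dibromo-2-chloro-1H-indole F5. NBS in DMF brominates its free C3 to give 9.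

2. Step 1.
- **What may go wrong:** base-induced breakdown of the azidoacetate may outrun its addition to the ortho-hindered aldehyde. Dehydration of the aldolate may stall. The hydroxide released may hydrolyse the ester.
- **Fallback:** the azide is brought in by substitution, with no azidoacetate enolate. It sets out from 1 and comes back at 4. Horner–Wadsworth–Emmons olefination of 1 with triethyl phosphonoacetate (NaH, THF) should give ethyl (E)-3-(2,5-dibromophenyl)acrylate F6. Br2 in CH2Cl2 adds anti to give racemic ethyl (2RS,3SR)-2,3-dibromo-3-(2,5-dibromophenyl)propanoate F7. NaN3 in DMF at rt displaces the α-bromide and then eliminates HBr, as in the standard preparation of α-azidochalcones and α-azidoacrylates, to give 4. The alkene geometry is not critical, since both isomers pass through azirine 5.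

3. Step 2.
- **What may go wrong:** bimolecular decay of the azirine/nitrene pair (dimerisation, tar formation) may compete with closure onto a C–H that is flanked by bromine. The energy content of the azide also limits scale.
- **Fallback:** a Fischer indole synthesis, which makes C3–C3a instead and involves no azide. It sets out from 10 and 11 and comes back at 6. Condensation in EtOH should give ethyl 2-[2-(2,5-dibromophenyl)hydrazinylidene]propanoate F8 as an E/Z mixture. Polyphosphoric acid at about 100–110 °C then triggers the [3,3]-shift onto the only free ortho carbon of the aryl ring, followed by loss of ammonia. This again allows only the 4,7-dibromo pattern of 6.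

Further compounds
F1 | step 5 | 4,7-dibromo-1H-indole-2-carboxylic acid | OC(=O)c1cc2c(Br)ccc(Br)c2[nH]1
F2 | step 5 | 4,7-dibromo-1H-indole | Brc1ccc(Br)c2[nH]ccc12
F3 | step 5 | tert-butyl 4,7-dibromoindole-1-carboxylate | CC(C)(C)OC(=O)n1ccc2c(Br)ccc(Br)c12
F4 | step 5 | tert-butyl 4,7-dibromo-2-chloroindole-1-carboxylate | CC(C)(C)OC(=O)n1c(Cl)cc2c(Br)ccc(Br)c12
F5 | step 5 | 4,7-dibromo-2-chloro-1H-indole | Clc1cc2c(Br)ccc(Br)c2[nH]1
F6 | step 1 | ethyl (E)-3-(2,5-dibromophenyl)acrylate | CCOC(=O)/C=C/c1cc(Br)ccc1Br
F7 | step 1 | ethyl (2RS,3SR)-2,3-dibromo-3-(2,5-dibromophenyl)propanoate (racemic, one enantiomer drawn) | CCOC(=O)[C@@H](Br)[C@@H](Br)c1cc(Br)ccc1Br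
F8 | step 2 | ethyl 2-[2-(2,5-dibromophenyl)hydrazinylidene]propanoate (E/Z mixture) | CCOC(=O)C(C)=NNc1cc(Br)ccc1Br
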